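## Structural features

Betaethrin H is a diaryl ether with no stereocentre. Two benzene rings are joined by a single oxygen between ring A carbon C2 and ring B carbon C1'. Ring A is 1,2,3,5-tetrasubstituted: C1 carries the hexadecanoyloxymethyl group, C2 the ether oxygen, C3 a free hydroxyl and C5 a methoxy group. Ring B is 1',3',5'-trisubstituted with the ether oxygen, a methyl group and a hydroxyl group mutually meta. The fragile parts are the benzylic ester on an electron-rich ring (lost by hydrogenolysis, solvolysis or base) and the two electron-rich phenols (oxidation, capture of electrophiles such as formaldehyde). The real difficulty is twofold: the ether oxygen on C2 is flanked by both ortho substituents, which makes a direct O-arylation hard, and three hydroxyl groups have to be told apart so that only the primary one is acylated. The key step uses the meta pattern of ring B: oxygen at C5' and methyl at C3' map onto C4 and C6 of a 4-oxy-6-methyl-2-pyrone, while C1' and C2' come from a two-carbon ethynyl group that the crowded ring A oxygen can carry easily.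

## Logic of the disconnections

**23 to 22.** The last cut is at the two acetal O–CH2 bonds on the C3 and C5' oxygens. Both phenols stay masked until the ester is in place, so no aryl ester can form. The forward step must cleave two aryl methoxymethyl ethers without touching a benzylic ester; this excludes hydrogenolysis and strong protic acid in a nucleophilic alcohol.

**22 to 19 and 20.** The acyl C–O bond of the ester is cut. This removes sixteen carbons in one step and leaves a single free hydroxyl in 19, so the acylation needs no selectivity, only mild neutral activation.

**19 to 18.** The O–Si bond on the benzylic oxygen is cut. A silyl ether is chosen because it survives butyllithium and heat and comes off with fluoride, which leaves the two acetals alone.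

**18 to 14 and 16 (key).** The C1'–C6' and C2'–C3' bonds of ring B are cut, with a CO2 bridge added back across C3' and C6'. This takes ring B apart into a one-step pyrone derivative and an ethynyl ether, and it replaces a hindered O-arylation by a cycloaddition at carbons remote from the crowded oxygen. The atom balance holds: 14 (C18H28O5Si) plus 16 (C8H10O4) minus CO2 is 18 (C25H38O7Si). The forward step needs one regiochemistry (alkyne CH to pyrone C6) and an alkyne that survives heating. The pyrone oxygen carries the same acetal as ring A so that one final operation frees both phenols. An acyl or sulfonyl group would make the pyrone more electron-poor, but could not be removed later beside the palmitate.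

**14 to 11, then to 8 and 9.** The alkyne is traced to a 1,2-dichlorovinyl ether, and the O–C(vinyl) bond is cut to the phenol and a C2 chloride. The oxygen attacks a linear two-carbon electrophile, so the flanking groups matter little. The forward steps need a base-stable phenol and groups inert to butyllithium at low temperature.

**8 to 7 to 6.** The O–Si bond is cut and the benzylic alcohol is traced to the methyl ester. The ester makes the neighbouring phenol distinguishable in the earlier protection step. The demands are selective silylation of a primary alcohol beside a hindered phenol, and a hydride reduction with non-acidic work-up.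

**6 to 5 to 3 to 1.** The acetal on the C3 oxygen is removed, the C3–O bond is traced to a C3–CHO bond (aryl migration to oxygen), and the formyl C–C bond is cut. This reaches a commercial salicylate whose only free position ortho to the hydroxyl is C3. The demands are ortho-selective formylation, an oxidation mild enough for a methyl ester and an electron-rich catechol, and alkylation of the C3 hydroxyl in preference to the hydrogen-bonded C2 hydroxyl.

**16 to 15.** The acetal O–CH2 bond on the pyrone 4-oxygen is cut, which leads to a commodity pyrone. Alkylation must occur on the 4-oxygen and not on C3 or the ring carbonyl oxygen.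

## Other disconnections considered

**Alternative 1:** The cut is the C1–C2 bond of ring A, which opens the ring to the masked triketo ester A2; ring B comes intact from orcinol A1. In the forward key step, base forms the enolate at the aryloxy-bearing methylene of A2, which adds to the ketone of the 2-oxo ester, and loss of water gives the arene A3.

- In favour: ring B is bought, not built, and no CO2 or pyrone protecting group is spent, which is better in atom economy than the chosen plan. The crowded C2–O bond is made by alkylation of a phenoxide, which is equal to the chosen plan in avoiding O-arylation. A3 emerges with the C3 hydroxyl free and a C1 ester, and no high temperature or labile alkyne is needed.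
- Against: A2 has three enolisable sites. The methylene between the 2-oxo ester and the enol ether is far more acidic than the aryloxy methylene, and its enolisation deactivates the very ketone that must be attacked. O-cyclisation to pyranones is a further competing path. The benzyl ether on ring B can only be removed by hydrogenolysis before the benzylic ester exists, so the phenols must be re-masked or the acylation made selective.
- Comparison: on structure both plans avoid the hindered arylation. On mechanism, a reversible ionic aldol with competing enolates stands against a pericyclic step whose regiochemistry is built into both partners. On step economy, A2 should need about five steps, followed by reduction, protecting-group exchange, acylation and deprotection, so no gain over twelve steps is expected.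

**Alternative 2:** The cut removes three bonds of ring A (C3–C4, C5–C6, C2–C3) and leads to the aryloxycyclobutenone A4 and methoxyacetylene A5. In the forward key step, heating opens A4 to a vinylketene, which adds A5; a second four-electron ring opening and a six-electron electrocyclisation then give the phenol A6.

- In favour: this is the most convergent plan. Three bonds and all four ring A substituents are set in one operation with no regiochemical doubt, which is better than the chosen key step in bonds formed. Like the chosen step it is pericyclic and driven by aromatisation, so it is equal on mechanistic reliability in principle.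
- Against: A4 is hard to reach. A (2+2) addition of an aryloxyketene to an unactivated terminal alkyne is poor, and squarate-based routes are long. A4 can also open and dimerise on storage. A5 is a very volatile, unstable reagent that must be made fresh. A6 carries a free C3 hydroxyl plus one aryl and one alkyl silyl ether, so masking, selective desilylation, acylation and final desilylation would take about four steps after the key step, against three here.
- Comparison: the key step itself is stronger in Alternative 2, but the supply of both partners is less secure than the one-step pyrone 16 and the phenol-derived alkyne 14, and the overall count is not expected to be lower.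

**Alternative 3:** The cut is at C1–C6 and C4–C5 of ring A and leads to the aryloxy enone A7 and dimethyl malonate A8. In the forward key step, NaOMe-mediated Michael addition of A8 to A7 is followed by Claisen acylation of the methyl ketone enolate, giving the cyclohexanedione A9.

- In favour: this is classical anion chemistry with cheap reagents and no pressure tube, unstable alkyne or carcinogenic alkylating agent in the key step. On practicality of reagents it is better than the chosen plan.
- Against: A9 is not aromatic. It needs ester hydrolysis and decarboxylation, dehydrogenation, and methylation of the C5 oxygen only. During aromatisation the α-aryloxy ketone offers loss of the aryloxy group as a competing way to the arene. The benzyl ether again clashes with the benzylic ester.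
- Comparison: on structure it builds ring A from acyclic carbons and buys ring B, the reverse of the chosen plan. On mechanism, several ionic equilibria and an oxidation replace one cycloaddition that delivers the arene directly. On step economy at least thirteen steps are expected, with less certainty in the late stage.

Key step: step 9

Assumption (remark on the chemistry): ring A is numbered C1 (CH2O), C2 (O-aryl), C3 (OH), C5 (OMe) and ring B C1' (O), C3' (CH3), C5' (OH); the acyl group is unbranched hexadecanoyl; the target has no stereocentre, so none has to be set.

## Route

Step 1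
Reactants: 1 methyl 2-hydroxy-5-methoxybenzoate (methyl 5-methoxysalicylate)
Product: 3 methyl 3-formyl-2-hydroxy-5-methoxybenzoate, via hydroxymethyl phenol 2 (not isolated)
Conditions: MgCl2 (2 equiv), Et3N (4 equiv), (CH2O)n (6 equiv), MeCN, reflux; then 1 M HCl
Reagents that add atoms: paraformaldehyde (reacts as formaldehyde), C=O
Why: Casnati–Skattebøl ortho-formylation: the magnesium phenoxide of 1 delivers formaldehyde only to the free position ortho to oxygen (C3; the para position carries OMe) to give 2 as its magnesium alkoxide, which a second formaldehyde oxidises by hydride transfer to 3; the ester slows but should not divert the reaction.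

Step 2
Reactants: 3 methyl 3-formyl-2-hydroxy-5-methoxybenzoate
Product: 5 methyl 2,3-dihydroxy-5-methoxybenzoate, via aryl formate 4 (not isolated)
Conditions: Na2CO3·1.5H2O2 (1.2 equiv), THF/H2O, rt, Ar; then 1 M HCl
Reagents that add atoms: hydrogen peroxide (released from Na2CO3·1.5H2O2), OO
Why: Dakin oxidation: hydroperoxide adds to the aldehyde, the aryl group (electron-rich through the ortho phenoxide) migrates to oxygen to give formate 4, and the carbonate hydrolyses it in the flask; the mild base should spare the methyl ester and exclusion of air protects the catechol.

Step 3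
Reactants: 5 methyl 2,3-dihydroxy-5-methoxybenzoate
Product: 6 methyl 2-hydroxy-5-methoxy-3-(methoxymethoxy)benzoate
Conditions: MOMCl (1.05 equiv), i-Pr2NEt (1.2 equiv), CH2Cl2, 0 °C
Reagents that add atoms: chloromethyl methyl ether (MOMCl), COCCl
Why: Selective O-alkylation of a phenol: the C2 hydroxyl is tied to the ester carbonyl by a hydrogen bond and flanked on both sides, so one equivalent of the alkylating agent with a weak amine base should take the free C3 hydroxyl.

Step 4
Reactants: 6 methyl 2-hydroxy-5-methoxy-3-(methoxymethoxy)benzoate
Product: 7 2-(hydroxymethyl)-4-methoxy-6-(methoxymethoxy)phenol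
Conditions: LiAlH4 (2 equiv), THF, 0 °C to rt; aq. KNaC4H4O6 work-up
Reagents that add atoms: none
Why: Hydride reduction of the aryl ester to the benzylic alcohol; the phenol is carried as its aluminate, the acetal is inert to hydride, and the neutral tartrate work-up avoids acid that could ionise the ortho-hydroxybenzyl alcohol.

Step 5
Reactants: 7 2-(hydroxymethyl)-4-methoxy-6-(methoxymethoxy)phenol
Product: 8 2-({[tert-butyl(dimethyl)silyl]oxy}methyl)-4-methoxy-6-(methoxymethoxy)phenol
Conditions: TBSCl (1.05 equiv), imidazole (2 equiv), CH2Cl2, 0 °C
Reagents that add atoms: tert-butyldimethylsilyl chloride (TBSCl), CC(C)(C)[Si](C)(C)Cl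
Why: Chemoselective silylation: the primary alcohol is unhindered while the phenol lies between two ortho substituents, so one equivalent of the bulky chlorosilane should react at the benzylic oxygen only.

Step 6
Reactants: 8 2-({[tert-butyl(dimethyl)silyl]oxy}methyl)-4-methoxy-6-(methoxymethoxy)phenol; 9 trichloroethylene
Product: 11 tert-butyl[(2-{[(E)-1,2-dichloroethenyl]oxy}-5-methoxy-3-(methoxymethoxy)phenyl)methoxy]dimethylsilane, via dichloroacetylene 10 (not isolated)
Conditions: K2CO3 (2 equiv), 9 (1.5 equiv), DMF, 70 °C, Ar (closed system; 10 is never isolated)
Reagents that add atoms: none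
Why: Addition of a phenoxide to a haloalkyne: base eliminates HCl from 9 to give 10 in low concentration, and the phenoxide adds anti to this slim linear electrophile, which is why even the doubly flanked oxygen should react and why the (E)-dichlorovinyl ether results.

Step 7
Reactants: 11 tert-butyl[(2-{[(E)-1,2-dichloroethenyl]oxy}-5-methoxy-3-(methoxymethoxy)phenyl)methoxy]dimethylsilane
Product: 14 tert-butyl{[2-(ethynyloxy)-5-methoxy-3-(methoxymethoxy)phenyl]methoxy}dimethylsilane, via chloroethynyl ether 12 (not isolated), via lithium acetylide 13 (not isolated)
Conditions: n-BuLi (2.3 equiv), THF, −78 to −40 °C; then H2O, −78 °C; cold neutral work-up, kept as a solution over a trace of Et3N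
Reagents that add atoms: none
Why: Dehydrohalogenation and halogen–metal exchange route to ynol ethers: deprotonation and loss of LiCl give 12, chlorine–lithium exchange gives 13, and water protonates it; at −78 °C the silyl ether, the acetal and the ring hydrogens should not be attacked, and the aryl group has no β-hydrogen for ketene-forming fragmentation.

Step 8
Reactants: 15 4-hydroxy-6-methyl-2H-pyran-2-one
Product: 16 4-(methoxymethoxy)-6-methyl-2H-pyran-2-one
Conditions: MOMCl (1.2 equiv), i-Pr2NEt (1.5 equiv), CH2Cl2, 0 °C to rt; Et3N-washed silica
Reagents that add atoms: chloromethyl methyl ether (MOMCl), COCCl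
Why: O-Alkylation of a vinylogous acid: the hard oxocarbenium-type electrophile should react at the 4-oxygen and keep the 2-pyrone form; the product is a vinylogous acylal and is therefore handled without acid.

Step 9
Reactants: 14 tert-butyl{[2-(ethynyloxy)-5-methoxy-3-(methoxymethoxy)phenyl]methoxy}dimethylsilane; 16 4-(methoxymethoxy)-6-methyl-2H-pyran-2-one
Product: 18 tert-butyl({5-methoxy-3-(methoxymethoxy)-2-[3-(methoxymethoxy)-5-methylphenoxy]phenyl}methoxy)dimethylsilane, via bridged lactone 17 (not isolated)
Conditions: 16 (3 equiv), o-xylene, i-Pr2NEt (0.1 equiv), 130 °C, Ar; 14 added slowly over 6 h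
Reagents that add atoms: none
Why: Thermal Diels–Alder reaction of the pyrone diene (C3=C4–C5=C6) with the alkyne of 14 forms both new bonds (O-bearing alkyne carbon to pyrone C3, alkyne CH to pyrone C6; C1'–C6' and C2'–C3' of ring B) in one asynchronous concerted event to give 17, which expels CO2 by cycloreversion and leaves the benzene ring. The closest known reaction type is the cycloaddition–decarboxylation of 2-pyrones with heteroatom-substituted alkynes (ynamines, alkoxyalkynes) to give anilines and aryl ethers. Ring B is closed by intermolecular (4+2) cycloaddition, four carbons from 16 and two from 14, and becomes aromatic by loss of the lactone bridge; no ionic exo or endo cyclisation is involved. No stereocentre remains, since the two bridgeheads of 17 are transient and disappear with CO2. The selectivity needed is regiochemical: the alkyne CH is the nucleophilic end (donation from the ether oxygen) and pyrone C6 the electrophilic end of the diene, while the enolate-like C3 bonds to the oxocarbenium-like alkyne carbon, so the ether oxygen, the methyl group and the protected hydroxyl end up mutually meta. Self-reaction of the alkyne should be held back by keeping 16 in excess and 14 dilute, with a trace of amine to exclude acid-catalysed addition to the ynol ether. The silyl ether, the acetals and the methyl ether are thermally inert under these conditions.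

Step 10
Reactants: 18 tert-butyl({5-methoxy-3-(methoxymethoxy)-2-[3-(methoxymethoxy)-5-methylphenoxy]phenyl}methoxy)dimethylsilane
Product: 19 {5-methoxy-3-(methoxymethoxy)-2-[3-(methoxymethoxy)-5-methylphenoxy]phenyl}methanol
Conditions: Bu4NF (1.1 equiv), THF, 0 °C
Reagents that add atoms: none
Why: Fluoride-mediated desilylation driven by the Si–F bond; the aryl acetals and the diaryl ether are inert to fluoride.

Step 11
Reactants: 19 {5-methoxy-3-(methoxymethoxy)-2-[3-(methoxymethoxy)-5-methylphenoxy]phenyl}methanol; 20 hexadecanoic acid (palmitic acid)
Product: 22 {5-methoxy-3-(methoxymethoxy)-2-[3-(methoxymethoxy)-5-methylphenoxy]phenyl}methyl hexadecanoate, via O-acylisourea 21 (not isolated)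
Conditions: 20 (1.2 equiv), i-PrN=C=N-i-Pr (1.3 equiv), DMAP (0.1 equiv), CH2Cl2, 0 °C to rt
Reagents that add atoms: none
Why: Steglich esterification: the carbodiimide activates 20 as 21 and DMAP passes the acyl group to the only free hydroxyl, a primary benzylic alcohol; both phenols are masked, so no aryl ester can form.

Step 12
Reactants: 22 {5-methoxy-3-(methoxymethoxy)-2-[3-(methoxymethoxy)-5-methylphenoxy]phenyl}methyl hexadecanoate
Product: 23 betaethrin H, [3-hydroxy-2-(3-hydroxy-5-methylphenoxy)-5-methoxyphenyl]methyl hexadecanoate
Conditions: ZnBr2 (3 equiv), n-PrSH (6 equiv), CH2Cl2, 0 °C to rt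
Reagents that add atoms: none
Why: Lewis-acid and thiol cleavage of acetals: ZnBr2 activates each methoxymethyl ether and the thiol captures the methoxymethyl cation, so no formaldehyde equivalent is left to attack the electron-rich rings; the medium is non-hydrolytic and alcohol-free, which should spare the benzylic ester from solvolysis and transesterification.

## Compound list

1 | methyl 2-hydroxy-5-methoxybenzoate (methyl 5-methoxysalicylate) | COC(=O)c1cc(OC)ccc1O | starting material
2 | methyl 2-hydroxy-3-(hydroxymethyl)-5-methoxybenzoate (magnesium salt in the flask) | COC(=O)c1cc(OC)cc(CO)c1O | intermediate (not isolated)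
3 | methyl 3-formyl-2-hydroxy-5-methoxybenzoate | COC(=O)c1cc(OC)cc(C=O)c1O | intermediate
4 | methyl 3-(formyloxy)-2-hydroxy-5-methoxybenzoate | COC(=O)c1cc(OC)cc(OC=O)c1O | intermediate (not isolated)
5 | methyl 2,3-dihydroxy-5-methoxybenzoate | COC(=O)c1cc(OC)cc(O)c1O | intermediate
6 | methyl 2-hydroxy-5-methoxy-3-(methoxymethoxy)benzoate | COCOc1cc(OC)cc(C(=O)OC)c1O | intermediate
7 | 2-(hydroxymethyl)-4-methoxy-6-(methoxymethoxy)phenol | COCOc1cc(OC)cc(CO)c1O | intermediate
8 | 2-({[tert-butyl(dimethyl)silyl]oxy}methyl)-4-methoxy-6-(methoxymethoxy)phenol | COCOc1cc(OC)cc(CO[Si](C)(C)C(C)(C)C)c1O | intermediate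
9 | trichloroethylene | ClC=C(Cl)Cl | starting material
10 | dichloroacetylene | ClC#CCl | intermediate (not isolated)
11 | tert-butyl[(2-{[(E)-1,2-dichloroethenyl]oxy}-5-methoxy-3-(methoxymethoxy)phenyl)methoxy]dimethylsilane | COCOc1cc(OC)cc(CO[Si](C)(C)C(C)(C)C)c1O/C(Cl)=C\Cl | intermediate
12 | tert-butyl({2-[(chloroethynyl)oxy]-5-methoxy-3-(methoxymethoxy)phenyl}methoxy)dimethylsilane | COCOc1cc(OC)cc(CO[Si](C)(C)C(C)(C)C)c1OC#CCl | intermediate (not isolated)
13 | lithium 2-[2-({[tert-butyl(dimethyl)silyl]oxy}methyl)-4-methoxy-6-(methoxymethoxy)phenoxy]ethyn-1-ide | COCOc1cc(OC)cc(CO[Si](C)(C)C(C)(C)C)c1OC#C[Li] | intermediate (not isolated)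
14 | tert-butyl{[2-(ethynyloxy)-5-methoxy-3-(methoxymethoxy)phenyl]methoxy}dimethylsilane | C#COc1c(CO[Si](C)(C)C(C)(C)C)cc(OC)cc1OCOC | intermediate
15 | 4-hydroxy-6-methyl-2H-pyran-2-one | CC1=CC(O)=CC(=O)O1 | starting material
16 | 4-(methoxymethoxy)-6-methyl-2H-pyran-2-one | COCOC1=CC(=O)OC(C)=C1 | intermediate
17 | 8-[2-({[tert-butyl(dimethyl)silyl]oxy}methyl)-4-methoxy-6-(methoxymethoxy)phenoxy]-5-(methoxymethoxy)-1-methyl-2-oxabicyclo[2.2.2]octa-5,7-dien-3-one (racemic; one enantiomer drawn, the bridgeheads are fixed relative to each other by the bicycle) | O=C1O[C@]2(C)C=C(OCOC)[C@H]1C(Oc3c(CO[Si](C)(C)C(C)(C)C)cc(OC)cc3OCOC)=C2 | intermediate (not isolated)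
18 | tert-butyl({5-methoxy-3-(methoxymethoxy)-2-[3-(methoxymethoxy)-5-methylphenoxy]phenyl}methoxy)dimethylsilane | COCOc1cc(C)cc(Oc2c(CO[Si](C)(C)C(C)(C)C)cc(OC)cc2OCOC)c1 | intermediate
19 | {5-methoxy-3-(methoxymethoxy)-2-[3-(methoxymethoxy)-5-methylphenoxy]phenyl}methanol | COCOc1cc(C)cc(Oc2c(CO)cc(OC)cc2OCOC)c1 | intermediate
20 | hexadecanoic acid (palmitic acid) | CCCCCCCCCCCCCCCC(=O)O | starting material
21 | O-hexadecanoyl-N,N'-diisopropylisourea | CCCCCCCCCCCCCCCC(=O)OC(=NC(C)C)NC(C)C | intermediate (not isolated)
22 | {5-methoxy-3-(methoxymethoxy)-2-[3-(methoxymethoxy)-5-methylphenoxy]phenyl}methyl hexadecanoate | CCCCCCCCCCCCCCCC(=O)OCc1cc(OC)cc(OCOC)c1Oc1cc(C)cc(OCOC)c1 | intermediate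
23 | betaethrin H, [3-hydroxy-2-(3-hydroxy-5-methylphenoxy)-5-methoxyphenyl]methyl hexadecanoate | CCCCCCCCCCCCCCCC(=O)OCc1cc(OC)cc(O)c1Oc1cc(C)cc(O)c1 | target

## Step count and least certain steps

Total: 12 steps. Longest linear sequence: 11 steps (steps 1 to 7 and 9 to 12); step 8 is a one-step side branch.

**Step 9 (key step).** The 4-alkoxy group makes the pyrone a less electron-poor diene, so the cycloaddition may be slower than thermal oligomerisation or adventitious hydration of the terminal ynol ether; partial loss of regiocontrol is the lesser risk. Fallback: the diaryl ether would be made by copper-catalysed O-arylation, setting out from 8. Commercial 3-bromo-5-methylphenol F1 would be protected with MOMCl and i-Pr2NEt to give 1-bromo-3-(methoxymethoxy)-5-methylbenzene F2. Ullmann coupling of 8 with F2 (CuI, picolinic acid, K3PO4, DMSO, 90 °C) should then deliver 18, where the route is rejoined. The hindered partner is the nucleophile and the aryl bromide is unhindered, which is the favourable arrangement for this coupling.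

**Step 7.** The terminal aryl ynol ether may decompose during work-up or concentration (hydration to an aryl acetate, polymerisation), and excess base may start ortho-metalation next to the acetal. Fallback: setting out from 11, the acetylide formed with n-BuLi would be trapped with Me3SiCl to give the storable silyl-capped alkyne tert-butyl{[5-methoxy-3-(methoxymethoxy)-2-{[(trimethylsilyl)ethynyl]oxy}phenyl]methoxy}dimethylsilane F3. This can be purified and kept, and would be unmasked with catalytic K2CO3 in MeOH/THF at 0 °C immediately before use, coming back at 14 as a solution that goes straight into step 9.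

**Step 12.** The Lewis acid may ionise the benzylic C–O bond of the ester (capture by thiol), or acetal fragments may alkylate the activated rings if scavenging is incomplete. Fallback: setting out from 18, all three acid-labile groups would be removed at once with 3 M aqueous HCl in THF at 40 °C to give the triol 2-(3-hydroxy-5-methylphenoxy)-3-(hydroxymethyl)-5-methoxyphenol F4. Its primary alcohol would then be acylated chemoselectively with vinyl palmitate and immobilised Candida antarctica lipase B in t-BuOMe at 40 °C, a method that leaves phenols unacylated, coming back at 23.

**Step 3.** Regiocontrol between the two phenols may be lost (double alkylation or alkylation of the C2 oxygen). Fallback: setting out from 3, the C2 oxygen would be blocked before the C3 oxygen exists: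
- benzylation (BnBr, K2CO3, DMF) to methyl 2-(benzyloxy)-3-formyl-5-methoxybenzoate F5;
- Baeyer–Villiger oxidation with mCPBA in CH2Cl2 to methyl 2-(benzyloxy)-3-(formyloxy)-5-methoxybenzoate F6;
- methanolysis (catalytic K2CO3, MeOH) to methyl 2-(benzyloxy)-3-hydroxy-5-methoxybenzoate F7;
- MOMCl and i-Pr2NEt to methyl 2-(benzyloxy)-5-methoxy-3-(methoxymethoxy)benzoate F8;
- hydrogenolysis (H2, Pd/C, EtOAc), coming back at 6.

**Step 5.** The phenol may be silylated in competition with the primary alcohol, or the silyl group may migrate between the two oxygens. Fallback: setting out from 7, both hydroxyls would be silylated with excess TBSCl and imidazole in DMF to give tert-butyl{[2-{[tert-butyl(dimethyl)silyl]oxy}-5-methoxy-3-(methoxymethoxy)phenyl]methoxy}dimethylsilane F9. The more labile aryl silyl ether would then be cleaved selectively with K2CO3 in MeOH at rt, coming back at 8.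

## Further compounds

F1 | step 9 | 3-bromo-5-methylphenol (purchased) | Cc1cc(O)cc(Br)c1
F2 | step 9 | 1-bromo-3-(methoxymethoxy)-5-methylbenzene | COCOc1cc(C)cc(Br)c1
F3 | step 7 | tert-butyl{[5-methoxy-3-(methoxymethoxy)-2-{[(trimethylsilyl)ethynyl]oxy}phenyl]methoxy}dimethylsilane | COCOc1cc(OC)cc(CO[Si](C)(C)C(C)(C)C)c1OC#C[Si](C)(C)C
F4 | step 12 | 2-(3-hydroxy-5-methylphenoxy)-3-(hydroxymethyl)-5-methoxyphenol | Cc1cc(O)cc(Oc2c(CO)cc(OC)cc2O)c1
F5 | step 3 | methyl 2-(benzyloxy)-3-formyl-5-methoxybenzoate | COC(=O)c1cc(OC)cc(C=O)c1OCc1ccccc1
F6 | step 3 | methyl 2-(benzyloxy)-3-(formyloxy)-5-methoxybenzoate | COC(=O)c1cc(OC)cc(OC=O)c1OCc1ccccc1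
F7 | step 3 | methyl 2-(benzyloxy)-3-hydroxy-5-methoxybenzoate | COC(=O)c1cc(OC)cc(O)c1OCc1ccccc1
F8 | step 3 | methyl 2-(benzyloxy)-5-methoxy-3-(methoxymethoxy)benzoate | COCOc1cc(OC)cc(C(=O)OC)c1OCc1ccccc1
F9 | step 5 | tert-butyl{[2-{[tert-butyl(dimethyl)silyl]oxy}-5-methoxy-3-(methoxymethoxy)phenyl]methoxy}dimethylsilane | COCOc1cc(OC)cc(CO[Si](C)(C)C(C)(C)C)c1O[Si](C)(C)C(C)(C)C
A1 | alternative 1 | orcinol (5-methylbenzene-1,3-diol) | Cc1cc(O)cc(O)c1
A2 | alternative 1 | ethyl (4E)-7-[3-(benzyloxy)-5-methylphenoxy]-4-methoxy-2,6-dioxohept-4-enoate | CCOC(=O)C(=O)C/C(OC)=C\C(=O)COc1cc(C)cc(OCc2ccccc2)c1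
A3 | alternative 1 | ethyl 2-[3-(benzyloxy)-5-methylphenoxy]-3-hydroxy-5-methoxybenzoate | CCOC(=O)c1cc(OC)cc(O)c1Oc1cc(C)cc(OCc2ccccc2)c1
A4 | alternative 2 | 4-[3-(tert-butyldimethylsilyloxy)-5-methylphenoxy]-3-[(tert-butyldimethylsilyloxy)methyl]cyclobut-2-en-1-one (racemic) | O=C1C=C(CO[Si](C)(C)C(C)(C)C)C1Oc1cc(C)cc(O[Si](C)(C)C(C)(C)C)c1
A5 | alternative 2 | methoxyacetylene (methoxyethyne) | COC#C
A6 | alternative 2 | 2-[3-(tert-butyldimethylsilyloxy)-5-methylphenoxy]-3-[(tert-butyldimethylsilyloxy)methyl]-5-methoxyphenol | COc1cc(O)c(Oc2cc(C)cc(O[Si](C)(C)C(C)(C)C)c2)c(CO[Si](C)(C)C(C)(C)C)c1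
A7 | alternative 3 | (3Z)-3-[3-(benzyloxy)-5-methylphenoxy]-5-[(tert-butyldimethylsilyl)oxy]pent-3-en-2-one (either alkene isomer would serve) | CC(=O)/C(Oc1cc(C)cc(OCc2ccccc2)c1)=C/CO[Si](C)(C)C(C)(C)C
A8 | alternative 3 | dimethyl malonate | COC(=O)CC(=O)OC
A9 | alternative 3 | methyl 5-[3-(benzyloxy)-5-methylphenoxy]-6-[(tert-butyldimethylsilyloxy)methyl]-2,4-dioxocyclohexane-1-carboxylate (mixture of diastereomers) | COC(=O)C1C(=O)CC(=O)C(Oc2cc(C)cc(OCc3ccccc3)c2)C1CO[Si](C)(C)C(C)(C)C
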